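**Compound numbers used throughout**

1 3,5-dimethoxyphenol; 2 2-chloro-3,5-dimethoxyphenol; 3 its 6-hydroxymethyl derivative (not isolated); 4 3-chloro-2-hydroxy-4,6-dimethoxybenzaldehyde; 5 biochanin A; 6 its 7-methyl ether; 7 the aryl potassium sulfate formed from 6 (not isolated); 8 the 5,8-dihydroxy isoflavone; 9 bis(4-bromophenyl)iodonium triflate; 10 the 8-(4-bromophenoxy) isoflavone with free 5-OH; 11 its 5-methyl ether; 12 trimethylsilylacetylene; 13 the aryl silyl alkyne; 14 the 2-silyl pentamethyl ether; 15 the pentamethyl ether; 16 the target. Atoms are numbered as in chromen-4-one, with primes for ring B.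

## Analysis of the target

The target 16 is a dimer of two isoflavones (3-arylchromen-4-ones) joined by a diaryl ether: C4' of ring B of an 8-chloro-5,7-dihydroxyisoflavone carries an oxygen that is bound to C8 of a second unit, 5,7-dihydroxy-3-(4-hydroxyphenyl)chromen-4-one (a genistein unit). It has no stereocentre, and the ether is not a hindered axis, so the task is one of constitution only. Three placements must be right: chlorine on C8 and not C6 of the first ring A, the ether oxygen on C8 and not C6 of the second ring A, and the aryl group on C3 and not C2 of both pyranones. The sensitive groups are these: five phenols, two of them chelated to the C4 carbonyls; the electron-rich rings A, which are oxidised and substituted easily; the pyranone rings C, which open when hydroxide or a secondary amine attacks C2; and the aryl chloride, which rules out hydrogenolysis for deprotection. The ether carbon C8 of the genistein unit lies between C7–O and C8a–O1, so the diaryl ether has two ortho substituents and is hard to make by an ordinary copper-mediated coupling. The strategy rests on ring C of the chlorinated unit. Its bonds C4–C3 and O1–C2 join a salicyl part (C4, C4a, C8a, O1, with chlorine already on ring A) to the carbons C2 and C3, and C3 carries ring B with the whole second isoflavone on its ether oxygen. If C2 and C3 come from an alkyne, and C4 and O1 from the formyl carbon and hydroxyl of a salicylaldehyde, one annulation closes ring C and joins two halves of similar size.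

## Retrosynthetic reasoning

16 from 15. The five O–CH3 bonds are cut first. Methyl ethers survive every step; free phenols would chelate the metals of the key step and oxidise; benzyl ethers would need hydrogenolysis, which endangers the C8–Cl bond. The forward step must cleave five aryl methyl ethers and leave the diaryl ether, the chloride and both pyranones untouched.

15 from 14. The C2–Si bond is cut. The silyl group has no place in the target and is carried only to steer the key step. The forward step is a fluoride-induced protodesilylation.

14 from 4 and 13 (key disconnection). Ring C of the chlorinated unit is opened at C4–C3 and O1–C2. This cut gives two pieces of comparable size, each from a simple aromatic starting material, and it removes an entire ring in one operation. It is preferred to a late cut of the diaryl ether, which would mean arylating a hindered phenol in the presence of two pyranones. The chlorine is already fixed on 4, next to the hydroxyl, before any chromone exists. The forward reaction has to cleave the formyl C–H bond of 4, insert the alkyne of 13 so that the aryl-bearing carbon bonds to the acyl carbon, and then form the C–O bond.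

13 from 11 and 12. The C(sp)–C(sp2) bond between the alkyne and ring B is cut. A bromine on ring B is a spectator through the ether formation and becomes the alkyne by a Sonogashira coupling.

11 from 10. The O5–CH3 bond is cut. The chelated 5-OH is capped so that 13 carries no free hydroxyl that could bind rhodium or copper in the key step.

10 from 8 and 9. The diaryl ether is cut on the side of ring B (O–C4') and not at C8. The hindered oxygen on C8 then acts as the nucleophile towards the aryl-iodonium salt 9, a type of arylation that tolerates two ortho substituents. The chelated 5-OH of 8 must stay out of the reaction.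

8 from 6 (through 7). The C8–O bond is cut. C8 is the only carbon para to the 5-OH, so an Elbs oxidation of the 5-phenoxide can put the oxygen nowhere else. The forward step has to do this without opening ring C.

6 from 5. The O7–CH3 bond is cut. The 7-OH of 5 is the most acidic hydroxyl and would compete in the oxidation and in the arylation, so it is methylated first; the chelated 5-OH is left free as the directing group.

4 from 2 (through 3). The bond between the formyl carbon and the ring is cut. In 2 one ortho position of the phenol is taken by chlorine, so an ortho-specific formylation has a single site.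

2 from 1. The C–Cl bond is cut. Both ortho positions of 1 are equivalent, so ortho-chlorination gives one product, and the chlorine then sits next to the oxygen that becomes O1.

## Alternatives that were turned down

Alternative 1: Ring A of the chlorinated unit is cut at C8–C8a and C4a–C5, so that ring C exists first as a 4-pyranone.
- Key step: the Brassard-type diene 4-chloro-1,3-dimethoxy-1-(trimethylsilyloxy)buta-1,3-diene A3 would attack C2 of 3,5-dibromo-4H-pyran-4-one A2 with its chlorine-bearing end. That carbon becomes C8, and C2 of A2 becomes C8a. The acetal carbon of A3 would then bond to the brominated C3 of A2 (future C4a), and elimination with collapse of the acetal would aromatise ring A to 3-bromo-8-chloro-5-hydroxy-7-methoxychromen-4-one A1.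
- For: the chlorine arrives on a defined carbon of the diene A3, so no electrophilic chlorination has to choose between C6 and C8. The 5-OH and 7-OMe come out differentiated, and the C3–Br bond of A1 is a handle for ring B.
- Against: such annulations are established on halogenated quinones, which are strong acceptors. C2 of the pyranone A2 is the β-carbon of a vinylogous ester in a ring with aromatic character and is far less electrophilic. The chlorine also lowers the nucleophilicity of the terminus of diene A3. A1 is only rings A and C of one unit, so ring B and the whole second isoflavone would still need a cross-coupling at C3.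
- Comparison: on the placement of chlorine this plan is the stronger one. The chosen route offers instead a chlorination at step 1 on the cheapest material, where the wrong isomer is symmetrical and easy to remove, a formylation with a single site, and a key step that joins the halves while it closes ring C.

Alternative 2: The bridging ring B is cut at C2'–C3' and C4'–C5'.
- Key step: the 2-pyranone 8-chloro-5,7-dimethoxy-3-(6-oxopyran-3-yl)chromen-4-one A5 would act as an electron-poor diene towards the aryl ethynyl ether 2-(ethynyloxy)-1,3,5-trimethoxybenzene A6. The adduct would aromatise by decarboxylation to 8-chloro-5,7-dimethoxy-3-[4-(2,4,6-trimethoxyphenoxy)phenyl]chromen-4-one A4, with the ether oxygen delivered to C4' by the alkyne.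
- For: the hindered diaryl ether is never made by a coupling, and no oxidation at C8 is needed. The polarity of the partners, with the nucleophilic alkyne CH of A6 adding to C6 of the pyranone ring of A5, leads to the para arrangement.
- Against: an aryl ethynyl ether such as A6 is labile, and A5 needs a synthesis of its own. The main weakness comes after A4: the trimethoxyphenoxy ring still has to become rings A and C of the second isoflavone. That means an acylation between two methoxy groups, cleavage of the one methoxy group between the acyl group and the ether oxygen while its neighbour on the other side of the acyl group stays, and ring closure. All of this happens in the presence of the finished chlorinated chromone, whose C6 is also nucleophilic. The sequence is linear and long.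
- Comparison: on the ether bond this plan is stronger. The chosen route makes that bond with an iodonium salt, which tolerates ortho substituents, and after the union of the halves it only deprotects.

Alternative 3: Ring A of the genistein unit is cut at C8–C8a and C4a–C5.
- Key step: the diene 4-(4-bromophenoxy)-1,3-dimethoxy-1-(trimethylsilyloxy)buta-1,3-diene A9 would add with its aryloxy-bearing end to C2 of 3-bromo-5-(4-methoxyphenyl)-4H-pyran-4-one A8, the CH next to the brominated carbon, which becomes C8a. It would then close onto the brominated C3 (future C4a) and aromatise to 8-(4-bromophenoxy)-5-hydroxy-7-methoxy-3-(4-methoxyphenyl)chromen-4-one A7. A7 is the same compound as 10.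
- For: the oxygen on C8 is in place from an acyclic precursor, so neither the persulfate oxidation nor the arylation of a hindered phenol is needed. If the annulation worked it would replace steps 3 to 5.
- Against: the doubt about a 4-pyranone as acceptor is the same as in Alternative 1. The unsymmetrical pyranone A8 and the diene A9 each need a synthesis of their own. The plan covers only the genistein half, so the chlorinated unit and the union would still require steps 1, 2 and 6 to 10 of the chosen route or an equivalent.
- Comparison: on the unambiguous placement of the C8 oxygen this plan is stronger. The chosen route reaches the same compound 10 by three known reactions from the purchasable isoflavone 5 and keeps its one uncertain step for the point where ring formation and fragment union coincide.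

Key step: step 8

Remark on the chemistry: part or all of the C2 silyl group may already be lost under the conditions of step 8. Both 14 and 15 lead on, and the route is written for the case that 14 is isolated.

## Route

Step 1
Reactants: 1 3,5-dimethoxyphenol
Product: 2 2-chloro-3,5-dimethoxyphenol
Conditions: SO2Cl2 (1.0 equiv), i-Bu2NH (8 mol %), toluene, 0 °C → rt
Reagents that add atoms: sulfuryl chloride, O=S(=O)(Cl)Cl
Why: Electrophilic aromatic chlorination; the amine-catalysed SO2Cl2 protocol directs chlorine ortho to a phenolic hydroxyl, and the two ortho positions of 1 are equivalent. The minor 4-chloro isomer is symmetrical and should be separable by chromatography or crystallisation.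

Step 2
Reactants: 2 2-chloro-3,5-dimethoxyphenol
Product: 4 3-chloro-2-hydroxy-4,6-dimethoxybenzaldehyde, via hydroxymethyl phenol 3 (not isolated)
Conditions: MgCl2 (1.5 equiv), Et3N (3.75 equiv), (CH2O)n (6.8 equiv), MeCN, reflux; then 1 M HCl
Reagents that add atoms: paraformaldehyde (reacts as formaldehyde), C=O
Why: Magnesium-mediated ortho-formylation (Casnati–Skattebøl): the magnesium phenoxide delivers formaldehyde to the free ortho carbon through a six-membered transition state, and the benzylic alkoxide of 3 is oxidised by a second formaldehyde in an Oppenauer-type hydride transfer. The other ortho carbon carries chlorine, so only one salicylaldehyde can form.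

Step 3
Reactants: 5 biochanin A (5,7-dihydroxy-3-(4-methoxyphenyl)chromen-4-one)
Product: 6 5-hydroxy-7-methoxy-3-(4-methoxyphenyl)chromen-4-one
Conditions: MeI (1.1 equiv), K2CO3 (1.2 equiv), acetone, 45 °C
Reagents that add atoms: iodomethane, CI
Why: Williamson ether synthesis; the 7-OH, para to the C4 carbonyl, is far more acidic than the 5-OH, which is hydrogen-bonded to that carbonyl, so one equivalent of base and MeI should methylate O7 only.

Step 4
Reactants: 6 5-hydroxy-7-methoxy-3-(4-methoxyphenyl)chromen-4-one
Product: 8 5,8-dihydroxy-7-methoxy-3-(4-methoxyphenyl)chromen-4-one, via aryl potassium sulfate 7 (not isolated)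
Conditions: K2S2O8 (1.5 equiv), 10% aq KOH, pyridine, 15 °C, 24 h; acidify to pH 5 and remove unchanged 6; then conc. HCl, Na2SO3, 90 °C, 30 min
Reagents that add atoms: K2S2O8 (dipotassium peroxodisulfate), [K+].[K+].[O-]S(=O)(=O)OOS(=O)(=O)[O-]
Why: Elbs persulfate oxidation: the 5-phenoxide attacks a peroxide oxygen through its para carbon, which is C8 and nothing else, and the aryl sulfate 7 is hydrolysed by acid. The 7-methyl ether keeps the more acidic hydroxyl out of play, and Na2SO3 protects the hydroquinone from air during hydrolysis.

Step 5
Reactants: 8 5,8-dihydroxy-7-methoxy-3-(4-methoxyphenyl)chromen-4-one; 9 bis(4-bromophenyl)iodonium triflate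
Product: 10 8-(4-bromophenoxy)-5-hydroxy-7-methoxy-3-(4-methoxyphenyl)chromen-4-one
Conditions: 9 (1.1 equiv), K2CO3 (1.2 equiv), degassed MeCN, 50 °C, argon
Reagents that add atoms: none
Why: Metal-free O-arylation of a phenoxide with a diaryliodonium salt: ligand exchange on trivalent iodine and ligand coupling give the diaryl ether and tolerate two ortho substituents. The chelated, peri-hindered 5-OH should stay out, and the symmetrical salt can transfer only a 4-bromophenyl group.

Step 6
Reactants: 10 8-(4-bromophenoxy)-5-hydroxy-7-methoxy-3-(4-methoxyphenyl)chromen-4-one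
Product: 11 8-(4-bromophenoxy)-5,7-dimethoxy-3-(4-methoxyphenyl)chromen-4-one
Conditions: Me2SO4 (3 equiv), K2CO3 (4 equiv), acetone, reflux
Reagents that add atoms: dimethyl sulfate, COS(=O)(=O)OC
Why: Williamson methylation of the chelated 5-OH, which needs excess reagent and heat but is routine for 5-hydroxyisoflavones; no other acidic site is left.

Step 7
Reactants: 11 8-(4-bromophenoxy)-5,7-dimethoxy-3-(4-methoxyphenyl)chromen-4-one; 12 trimethylsilylacetylene
Product: 13 5,7-dimethoxy-3-(4-methoxyphenyl)-8-[4-(2-trimethylsilylethynyl)phenoxy]chromen-4-one
Conditions: 12 (2 equiv), PdCl2(PPh3)2 (5 mol %), CuI (10 mol %), Et3N/DMF, 80 °C, sealed tube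
Reagents that add atoms: none
Why: Sonogashira coupling of the aryl bromide with the terminal alkyne. A tertiary amine is used because secondary amines add to C2 of chromones, and the silyl group stays on the alkyne since neither fluoride nor hydroxide is present.

Step 8
Reactants: 4 3-chloro-2-hydroxy-4,6-dimethoxybenzaldehyde; 13 5,7-dimethoxy-3-(4-methoxyphenyl)-8-[4-(2-trimethylsilylethynyl)phenoxy]chromen-4-one
Product: 14 8-chloro-3-[4-[[5,7-dimethoxy-3-(4-methoxyphenyl)-4-oxochromen-8-yl]oxy]phenyl]-5,7-dimethoxy-2-(trimethylsilyl)chromen-4-one
Conditions: 4 (1.5 equiv), [RhCl2(C5Me5)]2 (2.5 mol %), anhydrous Cu(OAc)2 (2.2 equiv), o-xylene, 120 °C, argon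
Reagents that add atoms: none
Why: The closest known reaction is the rhodium-catalysed oxidative annulation of salicylaldehydes with internal alkynes to 2,3-disubstituted chromones, applied here to a silyl aryl alkyne. The phenoxide of 4 binds trivalent rhodium, and acetate-assisted cleavage of the formyl C–H bond gives a five-membered acyl rhodacycle. Alkyne 13 inserts into the rhodium–acyl bond, which forms C4–C3 and leaves a seven-membered oxarhodacycle; C–O reductive elimination then forms O1–C2 and closes ring C, a six-membered pyranone made in a formal (4+2) annulation by contraction of the metallacycle. Cu(OAc)2 (divalent copper, two equivalents) returns the released monovalent rhodium to the trivalent state. The step needs one selectivity, the sense of insertion: the silyl-bearing carbon should end on rhodium and the aryl-bearing carbon on the acyl carbon, because a carbon–metal bond next to silicon is favoured and the bulky SiMe3 group avoids the forming C–C bond, as in Larock heteroannulations of silyl alkynes; this puts ring B on C3 (isoflavone) and not on C2 (flavone). No stereocentre is formed. The aryl chloride and the aryl ethers are inert to the catalyst, and the hydroxyl of 4 is the only free one in either partner, so there is one directing group and one C–H bond to cleave.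

Step 9
Reactants: 14 8-chloro-3-[4-[[5,7-dimethoxy-3-(4-methoxyphenyl)-4-oxochromen-8-yl]oxy]phenyl]-5,7-dimethoxy-2-(trimethylsilyl)chromen-4-one
Product: 15 8-chloro-3-[4-[[5,7-dimethoxy-3-(4-methoxyphenyl)-4-oxochromen-8-yl]oxy]phenyl]-5,7-dimethoxychromen-4-one
Conditions: Bu4NF (1.5 equiv), AcOH (1.5 equiv), THF, 0 °C → rt
Reagents that add atoms: none
Why: Fluoride-induced protodesilylation: fluoride attacks silicon and the C2–Si bond breaks to an sp2 carbanion that is stabilised by the adjacent ring oxygen and protonated at once, as in the removal of 2-silyl groups from heteroarenes made by Larock-type annulation. Acetic acid buffers the medium so that ring C is not opened by attack at C2.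

Step 10
Reactants: 15 8-chloro-3-[4-[[5,7-dimethoxy-3-(4-methoxyphenyl)-4-oxochromen-8-yl]oxy]phenyl]-5,7-dimethoxychromen-4-one
Product: 16 8-chloro-3-[4-[[5,7-dihydroxy-3-(4-hydroxyphenyl)-4-oxochromen-8-yl]oxy]phenyl]-5,7-dihydroxychromen-4-one (the target)
Conditions: BBr3 (15 equiv), CH2Cl2, −78 °C → rt, then 40 °C if needed; MeOH, then H2O
Reagents that add atoms: none
Why: Lewis acid cleavage of aryl methyl ethers: each ether oxygen binds boron and bromide removes the methyl group by SN2 attack at carbon. The diaryl ether offers no sp3 carbon and should survive, as should the aryl chloride and both pyranones; the two 5-methoxy groups, assisted by the C4 carbonyls, go first and the 7- and 4'-ethers follow on warming.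

## Compound list

1 | 3,5-dimethoxyphenol | COc1cc(O)cc(OC)c1 | starting material
2 | 2-chloro-3,5-dimethoxyphenol | COc1cc(O)c(Cl)c(OC)c1 | intermediate
3 | 2-chloro-6-(hydroxymethyl)-3,5-dimethoxyphenol (present as its magnesium salt) | OCc1c(O)c(Cl)c(OC)cc1OC | intermediate (not isolated)
4 | 3-chloro-2-hydroxy-4,6-dimethoxybenzaldehyde | O=Cc1c(O)c(Cl)c(OC)cc1OC | intermediate
5 | biochanin A, 5,7-dihydroxy-3-(4-methoxyphenyl)chromen-4-one | COc1ccc(cc1)-c1coc2cc(O)cc(O)c2c1=O | starting material
6 | 5-hydroxy-7-methoxy-3-(4-methoxyphenyl)chromen-4-one | COc1ccc(cc1)-c1coc2cc(OC)cc(O)c2c1=O | intermediate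
7 | potassium 5-hydroxy-7-methoxy-3-(4-methoxyphenyl)-4-oxochromen-8-yl sulfate | COc1ccc(cc1)-c1coc2c(OS(=O)(=O)[O-])c(OC)cc(O)c2c1=O.[K+] | intermediate (not isolated)
8 | 5,8-dihydroxy-7-methoxy-3-(4-methoxyphenyl)chromen-4-one | COc1ccc(cc1)-c1coc2c(O)c(OC)cc(O)c2c1=O | intermediate
9 | bis(4-bromophenyl)iodonium triflate | Brc1ccc([I+]c2ccc(Br)cc2)cc1.[O-]S(=O)(=O)C(F)(F)F | starting material
10 | 8-(4-bromophenoxy)-5-hydroxy-7-methoxy-3-(4-methoxyphenyl)chromen-4-one | COc1ccc(cc1)-c1coc2c(Oc3ccc(Br)cc3)c(OC)cc(O)c2c1=O | intermediate
11 | 8-(4-bromophenoxy)-5,7-dimethoxy-3-(4-methoxyphenyl)chromen-4-one | COc1ccc(cc1)-c1coc2c(Oc3ccc(Br)cc3)c(OC)cc(OC)c2c1=O | intermediate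
12 | trimethylsilylacetylene | C#C[Si](C)(C)C | starting material
13 | 5,7-dimethoxy-3-(4-methoxyphenyl)-8-[4-(2-trimethylsilylethynyl)phenoxy]chromen-4-one | C[Si](C)(C)C#Cc1ccc(Oc2c(OC)cc(OC)c3c(=O)c(-c4ccc(OC)cc4)coc23)cc1 | intermediate
14 | 8-chloro-3-[4-[[5,7-dimethoxy-3-(4-methoxyphenyl)-4-oxochromen-8-yl]oxy]phenyl]-5,7-dimethoxy-2-(trimethylsilyl)chromen-4-one | O=c1c(-c2ccc(Oc3c(OC)cc(OC)c4c(=O)c(-c5ccc(OC)cc5)coc34)cc2)c([Si](C)(C)C)oc2c(Cl)c(OC)cc(OC)c12 | intermediate
15 | 8-chloro-3-[4-[[5,7-dimethoxy-3-(4-methoxyphenyl)-4-oxochromen-8-yl]oxy]phenyl]-5,7-dimethoxychromen-4-one | O=c1c(-c2ccc(Oc3c(OC)cc(OC)c4c(=O)c(-c5ccc(OC)cc5)coc34)cc2)coc2c(Cl)c(OC)cc(OC)c12 | intermediate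
16 | 8-chloro-3-[4-[[5,7-dihydroxy-3-(4-hydroxyphenyl)-4-oxochromen-8-yl]oxy]phenyl]-5,7-dihydroxychromen-4-one | O=c1c(-c2ccc(Oc3c(O)cc(O)c4c(=O)c(-c5ccc(O)cc5)coc34)cc2)coc2c(Cl)c(O)cc(O)c12 | target

## Step count and uncertain steps

Total: 10 steps. Longest linear sequence: 8 steps (steps 3 to 10, from 5); the aldehyde branch adds steps 1 and 2.

**Step 8 (key step).**
- What may go wrong: insertion of the alkyne in the opposite sense, with the aryl-bearing carbon on rhodium, would place ring B on C2 and give the flavone skeleton. Loss of the silyl group from 13 before insertion would lead to insertion as a terminal alkyne in that same wrong sense, or to oxidative dimerisation by Cu(OAc)2. Decarbonylation of the acyl rhodacycle would divert 4.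
- Fallback: it sets out from 11, with 2 for the second partner, and comes back at 15. Miyaura borylation of 11 (B2pin2, PdCl2(dppf), KOAc, dioxane, 90 °C) gives 5,7-dimethoxy-3-(4-methoxyphenyl)-8-[4-(4,4,5,5-tetramethyl-1,3,2-dioxaborolan-2-yl)phenoxy]chromen-4-one F1. In parallel 2 is acetylated at its one free ortho position (Ac2O, BF3·OEt2, 90 °C, then aqueous hydrolysis of the boron chelate) to 1-(3-chloro-2-hydroxy-4,6-dimethoxyphenyl)ethanone F2. This is condensed with N,N-dimethylformamide dimethyl acetal to (E)-1-(3-chloro-2-hydroxy-4,6-dimethoxyphenyl)-3-(dimethylamino)prop-2-en-1-one F3 and cyclised with I2 in CHCl3 to 8-chloro-3-iodo-5,7-dimethoxychromen-4-one F4. Suzuki coupling of F1 with F4 (Pd(PPh3)4, Na2CO3, DME/H2O, 80 °C) gives 15. The C3–C1' bond is then made at a position fixed by the iodine, and the C8–Cl bond stays out of the coupling.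

**Step 4.**
- What may go wrong: low conversion, which is usual for persulfate oxidations; opening of ring C by hydroxide during the long exposure to aqueous alkali; further oxidation of the hydroquinone product.
- Fallback: it sets out from 6 and comes back at 11, and so also avoids the free hydroquinone. Methylation of 6 (Me2SO4, K2CO3, acetone, reflux) gives 5,7-dimethoxy-3-(4-methoxyphenyl)chromen-4-one F5. Bromination with N-bromosuccinimide in DMF should go to the less hindered C8 of the 5,7-dimethoxy ring and give 8-bromo-5,7-dimethoxy-3-(4-methoxyphenyl)chromen-4-one F6. Miyaura borylation (B2pin2, PdCl2(dppf), KOAc, dioxane, 100 °C) gives 5,7-dimethoxy-3-(4-methoxyphenyl)-8-(4,4,5,5-tetramethyl-1,3,2-dioxaborolan-2-yl)chromen-4-one F7, and oxidation with NaBO3·4H2O in THF/H2O gives 8-hydroxy-5,7-dimethoxy-3-(4-methoxyphenyl)chromen-4-one F8. Arylation of F8 with 9 (K2CO3, MeCN, 50 °C) gives 11.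

**Step 5.**
- What may go wrong: electron transfer from the hydroquinone monoanion to the iodonium salt, which would oxidise the substrate to the 5,8-quinone instead of arylating it; arylation on both oxygens.
- Fallback: it sets out from 8 and comes back at 10. An Ullmann-type coupling of 8 with 1-bromo-4-iodobenzene (CuI 10 mol %, picolinic acid 20 mol %, K3PO4, DMSO, 80 °C, argon) uses an aryl iodide that is not an oxidant; the C–I bond reacts before the C–Br bond. No new compound is made.

**Step 1.**
- What may go wrong: chlorination at the carbon between the two methoxy groups, para to the hydroxyl, and a second chlorination of the very electron-rich ring.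
- Fallback: it sets out from 1 and comes back at 2, and replaces electrophilic substitution by directed ortho-metalation. 1 is converted into 3,5-dimethoxyphenyl N,N-diethylcarbamate F9 (Et2NCOCl, K2CO3, MeCN, reflux). Lithiation with s-BuLi/TMEDA in THF at −78 °C occurs between the carbamate and a methoxy group, and quenching with C2Cl6 gives 2-chloro-3,5-dimethoxyphenyl N,N-diethylcarbamate F10. Cleavage of the carbamate (NaOH, EtOH/H2O, reflux) gives 2.

**Step 10.**
- What may go wrong: incomplete cleavage, because partly demethylated boron chelates precipitate from CH2Cl2 and the 7- and 4'-ethers then react slowly.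
- Fallback: it sets out from 15 and comes back at 16, in two stages with different reagents. BCl3 (CH2Cl2, 0 °C) cleaves only the two methoxy groups peri to the carbonyls and gives 8-chloro-5-hydroxy-3-[4-[[5-hydroxy-7-methoxy-3-(4-methoxyphenyl)-4-oxochromen-8-yl]oxy]phenyl]-7-methoxychromen-4-one F11. A melt of pyridine hydrochloride (185 °C) then removes the remaining three methyl groups and gives 16.

## Further compounds

F1 | step 8 | 5,7-dimethoxy-3-(4-methoxyphenyl)-8-[4-(4,4,5,5-tetramethyl-1,3,2-dioxaborolan-2-yl)phenoxy]chromen-4-one | COc1ccc(cc1)-c1coc2c(Oc3ccc(cc3)B3OC(C)(C)C(C)(C)O3)c(OC)cc(OC)c2c1=O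
F2 | step 8 | 1-(3-chloro-2-hydroxy-4,6-dimethoxyphenyl)ethanone | CC(=O)c1c(O)c(Cl)c(OC)cc1OC
F3 | step 8 | (E)-1-(3-chloro-2-hydroxy-4,6-dimethoxyphenyl)-3-(dimethylamino)prop-2-en-1-one | CN(C)/C=C/C(=O)c1c(O)c(Cl)c(OC)cc1OC
F4 | step 8 | 8-chloro-3-iodo-5,7-dimethoxychromen-4-one | O=c1c(I)coc2c(Cl)c(OC)cc(OC)c12
F5 | step 4 | 5,7-dimethoxy-3-(4-methoxyphenyl)chromen-4-one | COc1ccc(cc1)-c1coc2cc(OC)cc(OC)c2c1=O
F6 | step 4 | 8-bromo-5,7-dimethoxy-3-(4-methoxyphenyl)chromen-4-one | COc1ccc(cc1)-c1coc2c(Br)c(OC)cc(OC)c2c1=O
F7 | step 4 | 5,7-dimethoxy-3-(4-methoxyphenyl)-8-(4,4,5,5-tetramethyl-1,3,2-dioxaborolan-2-yl)chromen-4-one | COc1ccc(cc1)-c1coc2c(B3OC(C)(C)C(C)(C)O3)c(OC)cc(OC)c2c1=O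
F8 | step 4 | 8-hydroxy-5,7-dimethoxy-3-(4-methoxyphenyl)chromen-4-one | COc1ccc(cc1)-c1coc2c(O)c(OC)cc(OC)c2c1=O
F0 | step 5 | none | none
F9 | step 1 | 3,5-dimethoxyphenyl N,N-diethylcarbamate | CCN(CC)C(=O)Oc1cc(OC)cc(OC)c1
F10 | step 1 | 2-chloro-3,5-dimethoxyphenyl N,N-diethylcarbamate | CCN(CC)C(=O)Oc1cc(OC)cc(OC)c1Cl
F11 | step 10 | 8-chloro-5-hydroxy-3-[4-[[5-hydroxy-7-methoxy-3-(4-methoxyphenyl)-4-oxochromen-8-yl]oxy]phenyl]-7-methoxychromen-4-one | O=c1c(-c2ccc(Oc3c(OC)cc(O)c4c(=O)c(-c5ccc(OC)cc5)coc34)cc2)coc2c(Cl)c(OC)cc(O)c12
A1 | alternative 1 | 3-bromo-8-chloro-5-hydroxy-7-methoxychromen-4-one | COc1cc(O)c2c(=O)c(Br)coc2c1Cl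
A2 | alternative 1 | 3,5-dibromo-4H-pyran-4-one | O=c1c(Br)cocc1Br
A3 | alternative 1 | 4-chloro-1,3-dimethoxy-1-(trimethylsilyloxy)buta-1,3-diene | COC(O[Si](C)(C)C)=CC(OC)=CCl
A4 | alternative 2 | 8-chloro-5,7-dimethoxy-3-[4-(2,4,6-trimethoxyphenoxy)phenyl]chromen-4-one | COc1cc(OC)c(Oc2ccc(-c3coc4c(Cl)c(OC)cc(OC)c4c3=O)cc2)c(OC)c1
A5 | alternative 2 | 8-chloro-5,7-dimethoxy-3-(6-oxopyran-3-yl)chromen-4-one | O=c1ccc(co1)-c1coc2c(Cl)c(OC)cc(OC)c2c1=O
A6 | alternative 2 | 2-(ethynyloxy)-1,3,5-trimethoxybenzene | C#COc1c(OC)cc(OC)cc1OC
A7 | alternative 3 | 8-(4-bromophenoxy)-5-hydroxy-7-methoxy-3-(4-methoxyphenyl)chromen-4-one | COc1ccc(cc1)-c1coc2c(Oc3ccc(Br)cc3)c(OC)cc(O)c2c1=O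
A8 | alternative 3 | 3-bromo-5-(4-methoxyphenyl)-4H-pyran-4-one | COc1ccc(cc1)-c1cocc(Br)c1=O
A9 | alternative 3 | 4-(4-bromophenoxy)-1,3-dimethoxy-1-(trimethylsilyloxy)buta-1,3-diene | COC(O[Si](C)(C)C)=CC(OC)=COc1ccc(Br)cc1
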